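The numbers were set for the occasion; the result is computed.

**The gate.** Z stands between the charge and D in each of these flasks, and E, charged below J, is the limiting reagent, so I count everything as a fraction of the E charged.

| setting | north-east | east | north | west | south-west |
|---|---|---|---|---|---|
| E | 0.38 M | 0.38 M | 0.38 M | 0.38 M (fed, over 2.0 min) | 0.38 M |
| J | 0.418 M (fed, over 30 s) | 0.418 M (fed, over 2.0 min) | 0.418 M | 0.418 M | 0.418 M (in portions, 5, over 2.0 min) |
| time | 2.5 min | 2.5 min | 2.5 min | 2.5 min | 2.5 min |
| remark | all else is in the flask from the start; the feed brings no volume worth counting | all else is in the flask from the start; the feed brings no volume worth counting | everything together at the start | all else is in the flask from the start; the feed brings no volume worth counting | first portion at the start, last at 2.0 min |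

- the flask that comes out highest in amount of D, in percent of the E charged, or "all alike" when all lie within 1.5 percentage points (north-east / east / north / west / south-west / all alike)
- D at the end, in percent of the E charged, north-east
- D at the end, in percent of the E charged, east
- D at the end, in percent of the E charged, north
- D at the end, in percent of the E charged, west
- D at the end, in percent of the E charged, south-west

    E + J → Z + X (k1 = 0.030 /M/s)
    Z → D (k2 = 0.0040 /s)
    Z → Q (k3 = 0.0041 /s)
    E + X → E.X (k4 = 0.0013 /M/s)

**First freeze.** Two things about Z stay constant whatever the recipe: it leaves as D with a share of 0.494, and its lifetime, the reciprocal of the summed constants of its two exits, is 2.06 min. So I give each Z formed a credit, the fraction of it that has become D after a given time left: the share times one minus the exponential of minus time left over lifetime. A Z formed at the very start earns 0.347 by 2.5 min.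

**First doubt.** But E does not react at once. In north, at the mean of the two charges, the second-order time is 1.39 min, which is shorter than the run yet not short enough to ignore. That form gives a made fraction of 0.642 with a median moment of formation at 0.659 min. The credit there is 0.292, so I commit to 18.8% for north. The loss of E to X looks small, since even with X at the full E charge that step runs at 0.0394 of the charged rate of the first step.

**Second doubt.** Could a feed do better? In west, E arrives steadily, so formation rises about in step with time and the median moment falls near 1.41 min, which leaves a credit of 0.202, lower than in north. In north-east the feed time 30 s is shorter than the second-order time, so I expect it close behind north.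

**The forecast.** It names north, with north-east 15.6%, east 9.8%, north 17.5%, west 9.7% and south-west 10.1%, holding that “Early reaction gives Z the most time to turn into D”. Its north stands below my figure.

**The flask.** North reads 17.5%, the highest of the flasks, while north-east reads 15.5%, east 9.80%, west 9.73% and south-west 10.0%. In north, 31.4% of the charge stands as Z at 2.50 min, beside 17.9% as Q. D over everything made there is 0.262, which through the lifetime corresponds to 1.55 min of time left, shorter than the 1.84 min I allowed. The neighbour of west charged with 0.10 M of J made 15.8%, the feed credit turns that into 3.19%, and it reads 2.88%.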